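## The problem

The target 20 is two hexasubstituted benzene rings joined through one methylene carbon, which links carbon A5 of ring A to carbon B1 of ring B. It has no stereocentre, so the whole difficulty is regiochemical. Ring A carries a propanoyl group at A1 between hydroxyl groups at A2 and A6, a methyl group at A3, a hydroxyl group at A4 and the bridge at A5. Ring B repeats this pattern (bridge B1, hydroxyl B2, propanoyl B3, hydroxyl B4, methyl B5) with one exception: the oxygen at B6, para to the B3 ketone and flanked by the bridge and the methyl group, is a methyl ether. A synthesis must therefore make the diarylmethane bond as a true cross-coupling (electrophilic methylene coupling of two phloroglucinols also gives both symmetrical dimers), place a ketone between two oxygens on each ring, and tell one oxygen out of seven apart. Free methylene-bridged acylphloroglucinols are air-sensitive and exchange their halves under acid or base by reversible cleavage of the bridge, and 2,4,6-trialkoxybenzyl halides ionise readily. The phenols should therefore stay masked to the end, and strongly ionising benzylic intermediates are best avoided. The enabling feature is that A2, A3 and A4 form an O–C(CH3)–O unit identical with the 1,3-dicarbonyl unit of 2-methylcyclohexane-1,3-dione, with A5 as its α′ carbon, while A1 and A6 are an acyl-bearing and an oxygen-bearing carbon side by side, the pattern of an alkoxy-substituted acetylenic ketone. A cyclohexadiene made from the dione can take up such an alkyne across A2 and A5 and shed its two remaining CH2 groups as ethylene, which delivers ring A with all six substituents in place and the bridge already attached.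

## Retrosynthesis

**20 from 19.** The last operation cuts the four O–CH3 bonds at A2, A6, B2 and B4 of pentamethyl ether 19. Each of these oxygens is ortho to a ketone and the B6 oxygen alone is para to one, so a boron trihalide acting through a six-membered ketone chelate can tell them apart. Orthogonal protecting groups at B2 and B4 would need a desymmetrised ring B building block and several more steps. Compound 19 has the full skeleton but is stable to air, base and chromatography. The forward reaction must remove both ethers flanking each ketone and spare the B6 ether, which its two neighbours twist out of the ring plane.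

**19 from 17.** The B3–C(=O) bond is cut. Ring B of 17 has exactly one unsubstituted carbon, flanked by two methoxy groups and para to the third, so a Friedel–Crafts propanoylation has no regiochemical choice. The ketone cannot be carried from an earlier stage because an aryl ethyl ketone would not survive the enolate chemistry that builds the bridge. The free A4 hydroxyl of 17 is expected to be esterified as well, giving 18, and mild methanolysis returns the phenol. The Lewis acid must be mild enough not to cleave the electron-rich diarylmethane.

**17 from 10 and 14.** The A1–A2 and A5–A6 bonds are cut, so that ring A becomes siloxy methoxy cyclohexadiene 10 and the methoxy ynone 14. The forward path runs through bicyclic adduct 15 and aryl silyl ether 16.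
- This partition is preferred over other diene/alkyne partitions of ring A because the four diene carbons are exactly four carbons of the dione, and the alkyne needs only a ketone and one oxygen.
- The two partners are electronically matched: the benzyl-bearing diene terminus is the nucleophilic end and the oxygen-bearing alkyne carbon is the electrophilic end.
- A hexasubstituted benzene is traded for a diene two operations from an enone and a five-carbon ynone.
- The alkyne oxygen carries a methyl group, not an ethyl group. An ethyl ynol ether has a β-hydrogen and fragments to ethylene and a ketene near the temperature that ethylene extrusion from 15 requires. The methyl ether cannot do this and is removed in the last step all the same.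
- The forward reaction needs the stated regiochemistry and a diene and ynone that survive heating.

**14 from 11 and 12.** The C(sp)–C(=O) bond is cut. Lithium methoxyacetylide 13 is generated in the flask from 2-chloro-1,1-dimethoxyethane 11, which avoids handling volatile methoxyacetylene, and is acylated by N-methoxy-N-methylpropanamide 12. The chelated tetrahedral intermediate prevents a second addition.

**10 from 9.** The O–Si bond is cut. Kinetic deprotonation of enone 9 at the α′ carbon, the carbon that bears the benzyl group, gives the cross-conjugated enolate whose O-silylation is 10. Thermodynamic enolisation through the γ carbon would give a different diene with the wrong termini, so the enolate must be formed irreversibly at low temperature.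

**9 from 8, and 8 from 2 and 5.** The bond between the α′ carbon and the benzylic carbon is cut as a C=C bond. Aldol condensation of the kinetic enolate of vinylogous ester 2 with aldehyde 5 runs through aldolate 6 and mesylate 7 to arylidene enone 8, and hydrogenation gives 9. The neighbouring cut, alkylation of the same enolate with the 2,4,6-trimethoxy-3-methylbenzyl bromide, is one operation shorter on paper. It needs two extra steps to make a halide that ionises and self-condenses, whereas 5 is a stable solid. Either way the bridge carbon is set at the α′ position with no aromatic regiochemistry to control.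

**2 from 1, and 5 from 3.** The enol ether O–CH3 bond of 2 is cut back to 2-methylcyclohexane-1,3-dione 1; the dione is symmetrical, so only one enol ether can form. The formyl C–C bond of 5 is cut back to 2,4,6-trimethoxytoluene 3, whose two free positions are equivalent; Vilsmeier–Haack formylation passes through iminium salt 4.

## Roads not taken

**Alternative 1:** Danheiser benzannulation of ring B onto the bridge.
- Cut: the B1–B2 and B5–B6 bonds.
- Forward key step: heating 3-ethoxy-2-methylcyclobut-2-en-1-one A1 with the ring A-substituted alkynyl ether 1,3,5-tris(benzyloxy)-2-(3-methoxyprop-2-yn-1-yl)-4-methylbenzene A2. The cyclobutenone opens to a vinylketene, which adds to the alkyne; ring opening and 6π electrocyclisation then give 5-ethoxy-3-methoxy-4-methyl-2-[[2,4,6-tris(benzyloxy)-3-methylphenyl]methyl]phenol A3.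
- Merits: the three ring B oxygens arrive constitutionally different (OH, OEt, OMe), and ring A is unmasked by hydrogenolysis. This is better than the chosen plan, whose last step depends on chelation to single out B6.
- Weak points: A2 is an acid-sensitive ynol ether that must be made by alkylating a metallated methoxyacetylene with a labile trialkoxybenzyl halide. A1 needs ketene and 1-ethoxypropyne. After the annulation both propanoyl groups are still missing, and two Friedel–Crafts acylations must be run on a substrate with benzyl ethers that Lewis acids cleave.
- Comparison: the chosen plan answers with a ring A ketone that arrives in the ring-forming step, a single late acylation at a position with no alternative, and starting materials that are all purchased. The step counts are about equal.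

**Alternative 2:** biomimetic Claisen folding of a triketo ester.
- Cut: the A1–A6 bond.
- Forward key step: Mg(OMe)2 in methanol makes the C6 methylene of methyl 4-methyl-3,5,7-trioxo-2-[(2,4,6-trimethoxy-3-methylphenyl)methyl]nonanoate A4 attack its ester carbonyl. The product is 1-[2,4,6-trihydroxy-3-methyl-5-[(2,4,6-trimethoxy-3-methylphenyl)methyl]phenyl]propan-1-one A5.
- Merits: ring A appears with all three hydroxyls free, so the endgame only needs the ring B ketone and cleavage of two ethers. That is shorter and gentler than the fourfold cleavage of the chosen plan.
- Weak points: A4 is a doubly branched polycarbonyl chain whose assembly needs regiocontrolled polyanion acylations and alkylations. It can also cyclise to a 4-hydroxy-2-pyrone or by an aldol mode, and it is open to retro-Claisen cleavage by methoxide. The ring B acylation would then be run on a free triol.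
- Comparison: the chosen plan gives up the free hydroxyls in exchange for neutral, isolable intermediates and a ring closure in which two matched partners can combine in only one productive way.

**Alternative 3:** aryne insertion into propanoic acid for the ring B ketone.
- Cut: the B3–C(=O) and B4–O bonds.
- Forward key step: CsF releases the B3–B4 aryne from 3-(benzyloxy)-5-methoxy-6-methyl-2-(trimethylsilyl)phenyl trifluoromethanesulfonate A6, and propanoic acid adds across it by O-arylation and acyl migration. The product is 1-[6-(benzyloxy)-2-hydroxy-4-methoxy-3-methylphenyl]propan-1-one A7.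
- Merits: ring B is obtained with three differentiated oxygens, which is better than the chosen plan on that single point.
- Weak points: A6 is itself a pentasubstituted benzene that needs a multi-step regiocontrolled synthesis. The step installs only what a Friedel–Crafts acylation does in one operation. The real problem, the cross-coupling at the methylene bridge, is left to an electrophilic coupling of A7 with a ring A partner, where symmetrical dimers compete.
- Comparison: the chosen plan forms the bridge bond by enolate chemistry before ring A exists and so avoids that statistical problem.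

Key step: step 7

Remark: compounds 1, 3, 11 and 12 are taken as purchased; LiN(i-Pr)2 is used as a purchased solution; 10 and 14 are used freshly prepared.

## Route

Step 1
Reactants: 1 2-methylcyclohexane-1,3-dione
Product: 2 3-methoxy-2-methylcyclohex-2-en-1-one
Conditions: HC(OMe)3, MeOH, cat. TsOH·H2O, rt to 50 °C
Reagents that add atoms: trimethyl orthoformate, COC(OC)OC; methanol, CO
Why: Acid-catalysed enol etherification of a cyclic 1,3-dione to its vinylogous ester; the dione is symmetrical, so one product is possible, and the orthoformate consumes the water released.

Step 2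
Reactants: 3 2,4,6-trimethoxytoluene
Product: 5 2,4,6-trimethoxy-3-methylbenzaldehyde, via iminium chloride 4 (not isolated)
Conditions: POCl3, DMF, 0 °C to rt; then H2O, 50 °C
Reagents that add atoms: N,N-dimethylformamide, CN(C)C=O; water, O
Why: Vilsmeier–Haack formylation of a trialkoxyarene; the two free ring positions are equivalent, and the iminium group deactivates the ring against a second attack.

Step 3
Reactants: 2 3-methoxy-2-methylcyclohex-2-en-1-one; 5 2,4,6-trimethoxy-3-methylbenzaldehyde
Product: 8 (6E)-3-methoxy-2-methyl-6-[(2,4,6-trimethoxy-3-methylphenyl)methylidene]cyclohex-2-en-1-one, via lithium aldolate 6 (not isolated), via aldol mesylate 7 (not isolated)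
Conditions: LiN(i-Pr)2, THF, −78 °C; then 5; MsCl, −78 to 0 °C; DBU, rt
Reagents that add atoms: none
Why: Kinetic α′-deprotonation of the vinylogous ester (as in the Stork–Danheiser alkylation) and directed aldol addition, then mesylation of the aldolate and elimination to the conjugated arylidene ketone; the E geometry is expected on thermodynamic grounds and is erased in step 4.

Step 4
Reactants: 8 (6E)-3-methoxy-2-methyl-6-[(2,4,6-trimethoxy-3-methylphenyl)methylidene]cyclohex-2-en-1-one
Product: 9 3-methoxy-2-methyl-6-[(2,4,6-trimethoxy-3-methylphenyl)methyl]cyclohex-2-en-1-one (racemic)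
Conditions: H2 (1 atm), 10% Pd/C, EtOAc, rt
Reagents that add atoms: none
Why: Catalytic hydrogenation of the exocyclic trisubstituted enone double bond; the tetrasubstituted, alkoxy-bearing ring alkene is inert under these conditions, and the new stereocentre at C6 is racemic and is removed in step 5.

Step 5
Reactants: 9 3-methoxy-2-methyl-6-[(2,4,6-trimethoxy-3-methylphenyl)methyl]cyclohex-2-en-1-one
Product: 10 5-methoxy-6-methyl-2-[(2,4,6-trimethoxy-3-methylphenyl)methyl]-1-(trimethylsilyloxy)cyclohexa-1,5-diene
Conditions: LiN(i-Pr)2, THF, −78 °C; Me3SiCl, −78 °C to rt; pentane, filtration under argon; used crude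
Reagents that add atoms: chlorotrimethylsilane, C[Si](C)(C)Cl
Why: Irreversible kinetic deprotonation at the only α′ hydrogen gives the cross-conjugated enolate, and O-silylation gives the 2-siloxy diene; this is standard silyl dienol ether formation from 3-alkoxy enones.

Step 6
Reactants: 11 2-chloro-1,1-dimethoxyethane; 12 N-methoxy-N-methylpropanamide
Product: 14 1-methoxypent-1-yn-3-one, via lithium methoxyacetylide 13 (not isolated)
Conditions: 11, LiNEt2 (3 equiv, from Et2NH and n-BuLi), THF, 0 °C; then 12, −78 to −10 °C; inverse quench into cold aq. NaH2PO4/Et2O
Reagents that add atoms: none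
Why: Threefold base treatment of the chloroacetal (loss of methanol, loss of HCl, deprotonation) gives the alkoxyacetylide, which is acylated in a Weinreb ketone synthesis; the chelated tetrahedral intermediate holds until the acidic inverse quench, which also keeps amine and methoxide from adding to the ynone.

Step 7
Reactants: 10 5-methoxy-6-methyl-2-[(2,4,6-trimethoxy-3-methylphenyl)methyl]-1-(trimethylsilyloxy)cyclohexa-1,5-diene; 14 1-methoxypent-1-yn-3-one
Product: 17 1-[4-hydroxy-2,6-dimethoxy-3-methyl-5-[(2,4,6-trimethoxy-3-methylphenyl)methyl]phenyl]propan-1-one, via bicyclo[2.2.2]octadiene adduct 15 (not isolated), via aryl trimethylsilyl ether 16 (not isolated)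
Conditions: 14 (3 equiv), toluene, sealed tube, 110 °C, then 160 °C; then 1 M aq. HCl, THF, rt
Reagents that add atoms: none
Why: The electron-rich 1-methoxy-3-siloxy diene 10 adds the push–pull ynone 14 in an asynchronous, normal-electron-demand [4+2] cycloaddition in which the benzyl-bearing diene terminus, made nucleophilic by both the siloxy and the vinylogous methoxy group, bonds to the methoxy-bearing β-carbon of 14 (the A5–A6 bond) and the methoxy-bearing terminus bonds to the acyl-bearing α-carbon (the A1–A2 bond). Ring A is closed in this intermolecular cycloaddition as the cyclohexadiene ring of bicyclo[2.2.2]octadiene 15, with the diene held s-cis by its own ring. On further heating 15 loses its unsubstituted two-carbon bridge as ethylene by retro-[4+2] (Alder–Rickert reaction) to give aryl silyl ether 16, and dilute acid removes the silyl group to give 17. The closest known reaction type is the Alder–Rickert synthesis of resorcinol derivatives from 1-alkoxy-3-siloxycyclohexa-1,3-dienes and acetylenic ketones or esters, of which a heteroatom-substituted acetylenic ketone is a little-used member. No stereocentre is created, because both bridgehead carbons of 15 become aromatic carbons. The selectivity needed is regiochemical and is secured by the matched polarisation of the partners, the ketone making the β-carbon of 14 its electrophilic end; the opposite orientation would place the propanoyl group next to the benzyl carbon. The methyl ynol ether has no β-hydrogen and so cannot fragment to a ketene at these temperatures, and the two-stage heating lets the cycloaddition run before ethylene extrusion is forced.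

Step 8
Reactants: 17 1-[4-hydroxy-2,6-dimethoxy-3-methyl-5-[(2,4,6-trimethoxy-3-methylphenyl)methyl]phenyl]propan-1-one
Product: 19 1-[4-hydroxy-2,6-dimethoxy-3-methyl-5-[(2,4,6-trimethoxy-3-methyl-5-propanoylphenyl)methyl]phenyl]propan-1-one, via aryl propanoate 18 (not isolated)
Conditions: EtCOCl (3 equiv), TiCl4 (3 equiv), CH2Cl2, −20 to 0 °C; aqueous work-up; then K2CO3 (cat.), MeOH, rt
Reagents that add atoms: propanoyl chloride, CCC(=O)Cl
Why: Friedel–Crafts acylation at the only unsubstituted aromatic carbon, which is activated by two ortho and one para methoxy group; the A4 hydroxyl is esterified under the same conditions and is freed by base-catalysed methanolysis, which converges whatever the extent of O-acylation, and ring B without a free hydroxyl cannot leave the bridge under this mild base.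

Step 9
Reactants: 19 1-[4-hydroxy-2,6-dimethoxy-3-methyl-5-[(2,4,6-trimethoxy-3-methyl-5-propanoylphenyl)methyl]phenyl]propan-1-one
Product: 20 1-[3-[(2,4-dihydroxy-6-methoxy-5-methyl-3-propanoylphenyl)methyl]-2,4,6-trihydroxy-5-methylphenyl]propan-1-one
Conditions: BCl3 (10 equiv), CH2Cl2, −78 °C to rt; MeOH, then H2O, 0 °C
Reagents that add atoms: none
Why: Chelation-directed dealkylation of aryl methyl ethers ortho to a ketone: boron bound to the carbonyl oxygen activates the neighbouring O–CH3 bond for chloride attack, and excess reagent with warming is used to remove the second flanking ether of each ketone; the B6 ether, para to its ketone, has no chelating neighbour and should remain.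

## Compound list

1 | 2-methylcyclohexane-1,3-dione | CC1C(=O)CCCC1=O | starting material
2 | 3-methoxy-2-methylcyclohex-2-en-1-one | COC1=C(C)C(=O)CCC1 | intermediate
3 | 2,4,6-trimethoxytoluene | COc1cc(OC)c(C)c(OC)c1 | starting material
4 | N,N-dimethyl-1-(2,4,6-trimethoxy-3-methylphenyl)methaniminium chloride | C[N+](C)=Cc1c(OC)cc(OC)c(C)c1OC.[Cl-] | intermediate (not isolated)
5 | 2,4,6-trimethoxy-3-methylbenzaldehyde | O=Cc1c(OC)cc(OC)c(C)c1OC | intermediate
6 | lithium (4-methoxy-3-methyl-2-oxocyclohex-3-en-1-yl)(2,4,6-trimethoxy-3-methylphenyl)methanolate (racemic, mixture of diastereomers) | COC1=C(C)C(=O)C(CC1)C(O[Li])c1c(OC)cc(OC)c(C)c1OC | intermediate (not isolated)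
7 | (4-methoxy-3-methyl-2-oxocyclohex-3-en-1-yl)(2,4,6-trimethoxy-3-methylphenyl)methyl methanesulfonate (racemic, mixture of diastereomers) | COC1=C(C)C(=O)C(CC1)C(OS(C)(=O)=O)c1c(OC)cc(OC)c(C)c1OC | intermediate (not isolated)
8 | (6E)-3-methoxy-2-methyl-6-[(2,4,6-trimethoxy-3-methylphenyl)methylidene]cyclohex-2-en-1-one | COC1=C(C)C(=O)/C(=C/c2c(OC)cc(OC)c(C)c2OC)CC1 | intermediate
9 | 3-methoxy-2-methyl-6-[(2,4,6-trimethoxy-3-methylphenyl)methyl]cyclohex-2-en-1-one (racemic) | COC1=C(C)C(=O)C(Cc2c(OC)cc(OC)c(C)c2OC)CC1 | intermediate
10 | 5-methoxy-6-methyl-2-[(2,4,6-trimethoxy-3-methylphenyl)methyl]-1-(trimethylsilyloxy)cyclohexa-1,5-diene | COC1=C(C)C(O[Si](C)(C)C)=C(Cc2c(OC)cc(OC)c(C)c2OC)CC1 | intermediate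
11 | 2-chloro-1,1-dimethoxyethane | COC(CCl)OC | starting material
12 | N-methoxy-N-methylpropanamide | CCC(=O)N(C)OC | starting material
13 | lithium methoxyacetylide | COC#C[Li] | intermediate (not isolated)
14 | 1-methoxypent-1-yn-3-one | CCC(=O)C#COC | intermediate
15 | 1-[1,3-dimethoxy-6-methyl-4-[(2,4,6-trimethoxy-3-methylphenyl)methyl]-5-(trimethylsilyloxy)bicyclo[2.2.2]octa-2,5-dien-2-yl]propan-1-one (racemic) | COC12CCC(Cc3c(OC)cc(OC)c(C)c3OC)(C(O[Si](C)(C)C)=C1C)C(OC)=C2C(=O)CC | intermediate (not isolated)
16 | 1-[2,6-dimethoxy-3-methyl-5-[(2,4,6-trimethoxy-3-methylphenyl)methyl]-4-(trimethylsilyloxy)phenyl]propan-1-one | CCC(=O)c1c(OC)c(C)c(O[Si](C)(C)C)c(Cc2c(OC)cc(OC)c(C)c2OC)c1OC | intermediate (not isolated)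
17 | 1-[4-hydroxy-2,6-dimethoxy-3-methyl-5-[(2,4,6-trimethoxy-3-methylphenyl)methyl]phenyl]propan-1-one | CCC(=O)c1c(OC)c(C)c(O)c(Cc2c(OC)cc(OC)c(C)c2OC)c1OC | intermediate
18 | 3,5-dimethoxy-2-methyl-4-propanoyl-6-[(2,4,6-trimethoxy-3-methyl-5-propanoylphenyl)methyl]phenyl propanoate | CCC(=O)Oc1c(C)c(OC)c(C(=O)CC)c(OC)c1Cc1c(OC)c(C(=O)CC)c(OC)c(C)c1OC | intermediate (not isolated)
19 | 1-[4-hydroxy-2,6-dimethoxy-3-methyl-5-[(2,4,6-trimethoxy-3-methyl-5-propanoylphenyl)methyl]phenyl]propan-1-one | CCC(=O)c1c(OC)c(C)c(O)c(Cc2c(OC)c(C(=O)CC)c(OC)c(C)c2OC)c1OC | intermediate
20 | 1-[3-[(2,4-dihydroxy-6-methoxy-5-methyl-3-propanoylphenyl)methyl]-2,4,6-trihydroxy-5-methylphenyl]propan-1-one | CCC(=O)c1c(O)c(C)c(O)c(Cc2c(O)c(C(=O)CC)c(O)c(C)c2OC)c1O | target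

## Step count and risks

Total steps: 9. Longest linear sequence: 7 steps (1 → 2 → 8 → 9 → 10 → 17 → 19 → 20; the branch from 3 through 5 is equally long).

**Step 7 (key step).** The most likely failure is a cycloaddition that is too slow, because both diene termini are fully substituted and the dienophile carries a donor on its reacting carbon. Desilylation of 10, [1,5]-hydrogen shift isomerisation of the diene or oligomerisation of 14 could then take over; loss of regiocontrol is the lesser concern. The fallback gives up the cycloaddition for the union and joins preformed rings by Friedel–Crafts benzylation. It sets out from aldehyde 5 and comes back to the route at the target 20. Reduction of 5 with NaBH4 would give (2,4,6-trimethoxy-3-methylphenyl)methanol F1. Purchased 2-methylbenzene-1,3,5-triol would be propanoylated (EtCOCl, AlCl3) to 1-(2,4,6-trihydroxy-3-methylphenyl)propan-1-one F2. Slow addition of F1 to an excess of F2 with a catalytic Brønsted acid should capture the benzylic cation at the one free carbon of F2 and give 1-[2,4,6-trihydroxy-3-methyl-5-[(2,4,6-trimethoxy-3-methylphenyl)methyl]phenyl]propan-1-one F3 (the same compound as A5). Propanoylation of ring B as in step 8, with methanolysis of aryl esters, would give 1-[2,4,6-trihydroxy-3-methyl-5-[(2,4,6-trimethoxy-3-methyl-5-propanoylphenyl)methyl]phenyl]propan-1-one F4, and BCl3 would then remove the two ring B methyl groups ortho to the ketone to reach 20.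

**Step 8.** The Lewis acid and the HCl released may cleave or scramble the electron-rich diarylmethane by ipso attack at B1, or acylation at the hindered B3 position may stay incomplete. The fallback introduces the acyl carbon without a strong Lewis acid. It sets out from 17 and comes back at 19. Vilsmeier–Haack formylation (POCl3, DMF) would give 3-[(2-hydroxy-4,6-dimethoxy-3-methyl-5-propanoylphenyl)methyl]-2,4,6-trimethoxy-5-methylbenzaldehyde F5. Excess EtMgBr at −78 °C, which first forms the phenoxide and should spare the hindered ring A ketone, would give 1-[4-hydroxy-5-[[3-(1-hydroxypropyl)-2,4,6-trimethoxy-5-methylphenyl]methyl]-2,6-dimethoxy-3-methylphenyl]propan-1-one F6 (racemic). MnO2 oxidation of the benzylic alcohol would then give 19.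

**Step 9.** Dealkylation may stop after the first ortho ether of each ketone, the twisted B6 ether may be lost on forcing, or the bridge may scramble once both rings are free phenols. The fallback uses the fact that the fully demethylated compound is symmetrical. It sets out from 19 and comes back at 20. Exhaustive cleavage with BBr3 would give 1,1′-[methylenebis(2,4,6-trihydroxy-5-methyl-3,1-phenylene)]di(propan-1-one) F7. One equivalent of trimethylsilyldiazomethane in methanol/toluene should then methylate one of the two equivalent non-chelated hydroxyl groups para to the ketones, which are the most acidic. The outcome is statistical, and recovered F7 would be recycled.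

**Step 3.** The hindered, electron-rich aldehyde may add reversibly, so that retro-aldol cleavage returns starting materials before the aldolate is trapped, or proton exchange may lead to reaction at the γ carbon. The fallback forms the same bond by alkylation. It sets out from 5 and 2 and comes back at 9, bypassing step 4. The alcohol (2,4,6-trimethoxy-3-methylphenyl)methanol F1 would be converted under neutral Appel conditions (CBr4, PPh3, 0 °C) into 2-(bromomethyl)-1,3,5-trimethoxy-4-methylbenzene F8. F8 would be used at once, because it ionises easily, to alkylate the lithium enolate of 2 (LiN(i-Pr)2, THF, −78 °C).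

**Step 6.** Diethylamine or methoxide may add to the ynone during the quench, the ynol ether may be hydrated, or the amide base may attack the N-methoxy amide. The fallback separates carbon–carbon bond formation from ynone formation. It sets out from 11 and comes back at 14. Acetylide 13 would be added to propanal to give 1-methoxypent-1-yn-3-ol F9 (racemic). The amine would be washed out at this stage, where no Michael acceptor is present, and MnO2 oxidation would give 14.

## Further compounds

F1 | step 7 | (2,4,6-trimethoxy-3-methylphenyl)methanol | OCc1c(OC)cc(OC)c(C)c1OC
F2 | step 7 | 1-(2,4,6-trihydroxy-3-methylphenyl)propan-1-one | CCC(=O)c1c(O)cc(O)c(C)c1O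
F3 | step 7 | 1-[2,4,6-trihydroxy-3-methyl-5-[(2,4,6-trimethoxy-3-methylphenyl)methyl]phenyl]propan-1-one | CCC(=O)c1c(O)c(C)c(O)c(Cc2c(OC)cc(OC)c(C)c2OC)c1O
F4 | step 7 | 1-[2,4,6-trihydroxy-3-methyl-5-[(2,4,6-trimethoxy-3-methyl-5-propanoylphenyl)methyl]phenyl]propan-1-one | CCC(=O)c1c(O)c(C)c(O)c(Cc2c(OC)c(C(=O)CC)c(OC)c(C)c2OC)c1O
F5 | step 8 | 3-[(2-hydroxy-4,6-dimethoxy-3-methyl-5-propanoylphenyl)methyl]-2,4,6-trimethoxy-5-methylbenzaldehyde | CCC(=O)c1c(OC)c(C)c(O)c(Cc2c(OC)c(C=O)c(OC)c(C)c2OC)c1OC
F6 | step 8 | 1-[4-hydroxy-5-[[3-(1-hydroxypropyl)-2,4,6-trimethoxy-5-methylphenyl]methyl]-2,6-dimethoxy-3-methylphenyl]propan-1-one (racemic) | CCC(=O)c1c(OC)c(C)c(O)c(Cc2c(OC)c(C(O)CC)c(OC)c(C)c2OC)c1OC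
F7 | step 9 | 1,1′-[methylenebis(2,4,6-trihydroxy-5-methyl-3,1-phenylene)]di(propan-1-one) | CCC(=O)c1c(O)c(C)c(O)c(Cc2c(O)c(C)c(O)c(C(=O)CC)c2O)c1O
F8 | step 3 | 2-(bromomethyl)-1,3,5-trimethoxy-4-methylbenzene | BrCc1c(OC)cc(OC)c(C)c1OC
F9 | step 6 | 1-methoxypent-1-yn-3-ol (racemic) | CCC(O)C#COC
A1 | alternative 1 | 3-ethoxy-2-methylcyclobut-2-en-1-one | CCOC1=C(C)C(=O)C1
A2 | alternative 1 | 1,3,5-tris(benzyloxy)-2-(3-methoxyprop-2-yn-1-yl)-4-methylbenzene | COC#CCc1c(OCc2ccccc2)cc(OCc2ccccc2)c(C)c1OCc1ccccc1
A3 | alternative 1 | 5-ethoxy-3-methoxy-4-methyl-2-[[2,4,6-tris(benzyloxy)-3-methylphenyl]methyl]phenol | COc1c(C)c(OCC)cc(O)c1Cc1c(OCc2ccccc2)cc(OCc2ccccc2)c(C)c1OCc1ccccc1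
A4 | alternative 2 | methyl 4-methyl-3,5,7-trioxo-2-[(2,4,6-trimethoxy-3-methylphenyl)methyl]nonanoate (mixture of stereoisomers) | CCC(=O)CC(=O)C(C)C(=O)C(Cc1c(OC)cc(OC)c(C)c1OC)C(=O)OC
A5 | alternative 2 | 1-[2,4,6-trihydroxy-3-methyl-5-[(2,4,6-trimethoxy-3-methylphenyl)methyl]phenyl]propan-1-one | CCC(=O)c1c(O)c(C)c(O)c(Cc2c(OC)cc(OC)c(C)c2OC)c1O
A6 | alternative 3 | 3-(benzyloxy)-5-methoxy-6-methyl-2-(trimethylsilyl)phenyl trifluoromethanesulfonate | COc1cc(OCc2ccccc2)c([Si](C)(C)C)c(OS(=O)(=O)C(F)(F)F)c1C
A7 | alternative 3 | 1-[6-(benzyloxy)-2-hydroxy-4-methoxy-3-methylphenyl]propan-1-one | CCC(=O)c1c(O)c(C)c(OC)cc1OCc1ccccc1
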